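A direct plan would make the free pyrone A1, turn it with a methyleneiminium salt into the pyrone methide A3, and let ring A of purchased (2S)-pinocembrin A2 capture A3 in the last step.
Its weakest operation would be this C-alkylation of A2: C6 and C8 are both flanked by two ring oxygens, so nothing would steer the bridge to C8, and the 6-linked isomer A4 would form beside the target.
It would also be the step least welcome on late material: it would consume the only chiral and most costly compound, in excess, and end in an HPLC separation of isomers.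
The second weakness would be the stereocentre: C2 would be bought, not made, and would have to survive a warm buffered coupling in which a 5,7-dihydroxyflavanone could open to its chalcone and close again, so the ee of the product would rest on chance.

**Plan of the new route**
Cuts, in retrosynthetic order: C2–phenyl (asymmetric 1,4-addition to a chromone); O1–C2 together with C2 itself (one-carbon annulation of an ortho-hydroxyacetophenone); C4–C4a (acetylation); CH2–C3 of the pyrone (reductive benzylation). The C8–CH2 bond is never formed: the bridge carbon is bought as the formyl carbon of 2,4,6-trihydroxybenzaldehyde.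
Ring order: the pyrone first, then ring C built on ring A as a chromone, then the phenyl ring together with C2.
Regiochemistry: C8 (bridge) and C4a (ketone) are the two carbons ortho to O1 of the phloroglucinol ring A. A 4-O-benzyl-2,6-dihydroxybenzyl unit has a mirror plane through the bridge carbon, so acetylation can give one product only, and the only free hydroxyl ortho to the new ketone is the one next to the bridge.
Key-step feature: C2 bears only H and phenyl and is the β-carbon of the vinylogous ester O1–C2=C3–C4=O of the chromone, so the phenyl group and the stereocentre enter together under catalyst control.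
No arene is alkylated, so no 6-isomer can arise; C2 is created in the penultimate step and meets no base afterwards.

Key step: step 8

Remark on the chemistry: the (R)-ligand is assumed to give the (2S)-adduct, by analogy with the facial sense of this catalyst family on cyclic enones; if the first run showed the opposite sense, the (S)-ligand would be used with no other change.

**Step 1**
Reactants: 1 pentan-3-one
Product: 2 3-(trimethylsilyloxy)pent-2-ene (Z/E mixture)
Conditions: Me3SiOSO2CF3 (1.05 equiv), Et3N (1.2 equiv), Et2O, 0 °C → rt; distillation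
Reagents that add atoms: trimethylsilyl trifluoromethanesulfonate, C[Si](C)(C)OS(=O)(=O)C(F)(F)F
Why: Soft enolisation and O-silylation of a symmetrical ketone (silyl enol ether formation) can give one constitution only, and the double-bond geometry is lost in step 2.

**Step 2**
Reactants: 2 3-(trimethylsilyloxy)pent-2-ene; 3 malonyl dichloride
Product: 5 6-ethyl-4-hydroxy-5-methyl-2H-pyran-2-one, via keto acid chloride 4 (not isolated)
Conditions: Et2O, −78 °C → rt, 12 h; the pyrone is collected by filtration or crystallisation
Reagents that add atoms: none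
Why: In this acylation of a silyl enol ether by malonyl dichloride the enol carbon is C-acylated with loss of Me3SiCl to give 4, whose enol oxygen closes the lactone by 6-exo-trig O-acylation before the dione tautomerises to the 4-hydroxy-2-pyrone; no stereocentre remains.

**Step 3**
Reactants: 6 2,4,6-trihydroxybenzaldehyde
Product: 7 4-(benzyloxy)-2,6-dihydroxybenzaldehyde
Conditions: BnBr (1.0 equiv), CsHCO3 (1.2 equiv), MeCN, 60 °C; chromatography or crystallisation
Reagents that add atoms: benzyl bromide, BrCc1ccccc1
Why: In this Williamson etherification the weak base should ionise only the 4-OH, which is para to the formyl group, most acidic and least hindered, while the ortho pair is engaged with the carbonyl by hydrogen bonding, so the mirror plane through C1 and C4 is kept.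

**Step 4**
Reactants: 7 4-(benzyloxy)-2,6-dihydroxybenzaldehyde; 5 6-ethyl-4-hydroxy-5-methyl-2H-pyran-2-one
Product: 9 3-{[4-(benzyloxy)-2,6-dihydroxyphenyl]methyl}-6-ethyl-4-hydroxy-5-methyl-2H-pyran-2-one, via arylidene pyrandione 8 (not isolated)
Conditions: 5 (1.05 equiv), diethyl 2,6-dimethyl-1,4-dihydropyridine-3,5-dicarboxylate (Hantzsch ester, 1.1 equiv), L-proline (20 mol %), EtOH, 40 °C, N2
Reagents that add atoms: none
Why: Three-component reductive alkylation (Knoevenagel condensation at C3, the only free nucleophilic carbon of the pyrone, then 1,4-transfer hydrogenation of 8 by the Hantzsch ester) joins the two halves through the former formyl carbon, so the place of the bridge between two equivalent hydroxyls is fixed by the starting material and not by an arene substitution.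

**Step 5**
Reactants: 9 3-{[4-(benzyloxy)-2,6-dihydroxyphenyl]methyl}-6-ethyl-4-hydroxy-5-methyl-2H-pyran-2-one
Product: 11 3-{[3-acetyl-4-(benzyloxy)-2,6-dihydroxyphenyl]methyl}-6-ethyl-4-hydroxy-5-methyl-2H-pyran-2-one, via ketiminium chloride 10 (not isolated)
Conditions: MeCN (10 equiv), ZnCl2 (1.5 equiv), HCl (g), Et2O, 0 °C, 24 h; then H2O, 90 °C, 1 h
Reagents that add atoms: acetonitrile, CC#N; water, O
Why: In this Houben–Hoesch acylation of a phloroglucinol-type ring the only free ring carbons, C3 and C5, are equivalent by symmetry, so one ketimine 10 can form, its charge stops a second acylation, and hydrolysis leaves a ketone flanked by the benzyl ether on one side and a free hydroxyl on the other.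

**Step 6**
Reactants: 11 3-{[3-acetyl-4-(benzyloxy)-2,6-dihydroxyphenyl]methyl}-6-ethyl-4-hydroxy-5-methyl-2H-pyran-2-one
Product: 13 5-(benzyloxy)-8-[(6-ethyl-4-hydroxy-5-methyl-2-oxo-2H-pyran-3-yl)methyl]-7-hydroxy-4H-chromen-4-one, via enaminone 12 (not isolated)
Conditions: t-BuOCH(NMe2)2 (4 equiv), PhMe, 70 °C; then AcOH–H2O, 60 °C
Reagents that add atoms: tert-butoxybis(dimethylamino)methane, CN(C)C(OC(C)(C)C)N(C)C
Why: Aminomethylenation of the acetyl group gives 12, and acid-promoted 6-endo addition–elimination (loss of Me2NH) closes ring C as a chromone through the only free oxygen ortho to the ketone, which is the one next to the bridge, so the pyronylmethyl group must end at C8; the reagent carries no transferable methyl group, so the acidic pyrone hydroxyl is not alkylated.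

**Step 7**
Reactants: 13 5-(benzyloxy)-8-[(6-ethyl-4-hydroxy-5-methyl-2-oxo-2H-pyran-3-yl)methyl]-7-hydroxy-4H-chromen-4-one
Product: 14 benzyl 5-(benzyloxy)-8-[(4-{[(benzyloxy)carbonyl]oxy}-6-ethyl-5-methyl-2-oxo-2H-pyran-3-yl)methyl]-4-oxo-4H-chromen-7-yl carbonate
Conditions: CbzCl (2.5 equiv), pyridine, CH2Cl2, 0 °C → rt
Reagents that add atoms: benzyl chloroformate, O=C(Cl)OCc1ccccc1
Why: O-Acylation with a chloroformate masks the phenol and the vinylogous acid of the pyrone (whose C3 and C5 are blocked, so only O-acylation is possible) as benzyl carbonates, which keep these groups from binding palladium in step 8, make the chromone a better acceptor and leave in the same hydrogenolysis as the benzyl ether.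

**Step 8**
Reactants: 14 benzyl 5-(benzyloxy)-8-[(4-{[(benzyloxy)carbonyl]oxy}-6-ethyl-5-methyl-2-oxo-2H-pyran-3-yl)methyl]-4-oxo-4H-chromen-7-yl carbonate; 15 phenylboronic acid
Product: 16 benzyl (2S)-5-(benzyloxy)-8-[(4-{[(benzyloxy)carbonyl]oxy}-6-ethyl-5-methyl-2-oxo-2H-pyran-3-yl)methyl]-4-oxo-2-phenyl-3,4-dihydro-2H-chromen-7-yl carbonate
Conditions: 15 (2.0 equiv), Pd(OCOCF3)2 (5 mol %), (R)-4-tert-butyl-2-(pyridin-2-yl)-4,5-dihydrooxazole (6 mol %), NH4PF6 (30 mol %), H2O (5 equiv), ClCH2CH2Cl, 60 °C
Reagents that add atoms: none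
Why: Transmetalation of 15 to the cationic pyridine–oxazoline complex of divalent palladium gives an aryl–palladium species that binds C2=C3 of the chromone and inserts it, phenyl going to C2 and palladium to C3, after which water protonates the palladium enolate, frees the flavanone and returns the hydroxo complex; this is the asymmetric conjugate addition of arylboronic acids to chromones, a known catalytic entry to flavanones. No ring is closed here, since ring C exists from step 6 and is only saturated at C2–C3. The new stereocentre C2 is set in the insertion step by the ligand, whose tert-butyl group shields one face of the bound enone, so the (R)-ligand should deliver phenyl to the face that gives (2S). The step needs chemoselectivity for the chromone over the pyrone, which the substrate secures because C2 of the chromone is an unsubstituted β-carbon whereas both pyrone double bonds are tetrasubstituted and electron-rich. It needs a free coordination site on palladium and an electrophilic acceptor, which the two carbonates secure by masking the acidic hydroxyls and weakening the donor at C7. It needs the product to keep its configuration, which the neutral to weakly acidic medium secures because ring opening to the chalcone requires base.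

**Step 9**
Reactants: 16 benzyl (2S)-5-(benzyloxy)-8-[(4-{[(benzyloxy)carbonyl]oxy}-6-ethyl-5-methyl-2-oxo-2H-pyran-3-yl)methyl]-4-oxo-2-phenyl-3,4-dihydro-2H-chromen-7-yl carbonate
Product: 17 (2S)-8-[(6-ethyl-4-hydroxy-5-methyl-2-oxo-2H-pyran-3-yl)methyl]-5,7-dihydroxy-2-phenyl-2,3-dihydro-4H-chromen-4-one
Conditions: H2 (1 atm), 10 % Pd/C, EtOAc–MeOH, rt; stopped when hydrogen uptake ends
Reagents that add atoms: none
Why: Hydrogenolysis of the benzyl ether and of both benzyl carbonates (which lose CO2) under neutral conditions frees the three hydroxyls without a base or Lewis acid that could open ring C, so C2 should stay (S), while the tetrasubstituted pyrone double bonds and the ketone are expected to survive.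

**Compound list**
1 | pentan-3-one | CCC(=O)CC | starting material
2 | 3-(trimethylsilyloxy)pent-2-ene (Z/E mixture) | CC=C(CC)O[Si](C)(C)C | intermediate
3 | malonyl dichloride | O=C(Cl)CC(=O)Cl | starting material
4 | 4-methyl-3,5-dioxoheptanoyl chloride | CCC(=O)C(C)C(=O)CC(=O)Cl | intermediate
5 | 6-ethyl-4-hydroxy-5-methyl-2H-pyran-2-one | CCc1oc(=O)cc(O)c1C | intermediate
6 | 2,4,6-trihydroxybenzaldehyde | O=Cc1c(O)cc(O)cc1O | starting material
7 | 4-(benzyloxy)-2,6-dihydroxybenzaldehyde | O=Cc1c(O)cc(OCc2ccccc2)cc1O | intermediate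
8 | 3-{[4-(benzyloxy)-2,6-dihydroxyphenyl]methylidene}-6-ethyl-5-methyl-2H-pyran-2,4(3H)-dione (double-bond geometry not defined) | CCC1=C(C)C(=O)C(=Cc2c(O)cc(OCc3ccccc3)cc2O)C(=O)O1 | intermediate
9 | 3-{[4-(benzyloxy)-2,6-dihydroxyphenyl]methyl}-6-ethyl-4-hydroxy-5-methyl-2H-pyran-2-one | CCc1oc(=O)c(Cc2c(O)cc(OCc3ccccc3)cc2O)c(O)c1C | intermediate
10 | 1-{6-(benzyloxy)-3-[(6-ethyl-4-hydroxy-5-methyl-2-oxo-2H-pyran-3-yl)methyl]-2,4-dihydroxyphenyl}ethan-1-iminium chloride | CC(=[NH2+])c1c(OCc2ccccc2)cc(O)c(Cc2c(O)c(C)c(CC)oc2=O)c1O.[Cl-] | intermediate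
11 | 3-{[3-acetyl-4-(benzyloxy)-2,6-dihydroxyphenyl]methyl}-6-ethyl-4-hydroxy-5-methyl-2H-pyran-2-one | CC(=O)c1c(OCc2ccccc2)cc(O)c(Cc2c(O)c(C)c(CC)oc2=O)c1O | intermediate
12 | (2E)-1-{6-(benzyloxy)-3-[(6-ethyl-4-hydroxy-5-methyl-2-oxo-2H-pyran-3-yl)methyl]-2,4-dihydroxyphenyl}-3-(dimethylamino)prop-2-en-1-one | CN(C)/C=C/C(=O)c1c(OCc2ccccc2)cc(O)c(Cc2c(O)c(C)c(CC)oc2=O)c1O | intermediate
13 | 5-(benzyloxy)-8-[(6-ethyl-4-hydroxy-5-methyl-2-oxo-2H-pyran-3-yl)methyl]-7-hydroxy-4H-chromen-4-one | O=c1ccoc2c(Cc3c(O)c(C)c(CC)oc3=O)c(O)cc(OCc3ccccc3)c12 | intermediate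
14 | benzyl 5-(benzyloxy)-8-[(4-{[(benzyloxy)carbonyl]oxy}-6-ethyl-5-methyl-2-oxo-2H-pyran-3-yl)methyl]-4-oxo-4H-chromen-7-yl carbonate | O=c1ccoc2c(Cc3c(OC(=O)OCc4ccccc4)c(C)c(CC)oc3=O)c(OC(=O)OCc3ccccc3)cc(OCc3ccccc3)c12 | intermediate
15 | phenylboronic acid | OB(O)c1ccccc1 | starting material
16 | benzyl (2S)-5-(benzyloxy)-8-[(4-{[(benzyloxy)carbonyl]oxy}-6-ethyl-5-methyl-2-oxo-2H-pyran-3-yl)methyl]-4-oxo-2-phenyl-3,4-dihydro-2H-chromen-7-yl carbonate | O=C1C[C@@H](c2ccccc2)Oc2c(Cc3c(OC(=O)OCc4ccccc4)c(C)c(CC)oc3=O)c(OC(=O)OCc3ccccc3)cc(OCc3ccccc3)c12 | intermediate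
17 | (2S)-8-[(6-ethyl-4-hydroxy-5-methyl-2-oxo-2H-pyran-3-yl)methyl]-5,7-dihydroxy-2-phenyl-2,3-dihydro-4H-chromen-4-one | CCc1oc(=O)c(Cc2c(O)cc(O)c3c2O[C@H](c2ccccc2)CC3=O)c(O)c1C | target

**Step count and risks**
Total: 9 steps. Longest linear sequence: 8 steps (steps 1, 2, 4, 5, 6, 7, 8, 9, from pentan-3-one); the arene branch from 2,4,6-trihydroxybenzaldehyde runs through 7 steps.

The three steps most likely to fail:

Step 8 (asymmetric arylation). Insertion into an electron-rich, doubly ortho-substituted chromone may be slow, so that protodeboronation of 15 outruns addition. Facial discrimination may be insufficient, or the enol carbonate may be hydrolysed and the freed pyrone may then bind the catalyst. The fallback gives up asymmetric catalysis for ring closure of a chalcone followed by resolution. It sets out from 11: aldol condensation with benzaldehyde and pyrrolidine in EtOH at 60 °C would give the chalcone 3-({4-(benzyloxy)-2,6-dihydroxy-3-[(2E)-3-phenylprop-2-enoyl]phenyl}methyl)-6-ethyl-4-hydroxy-5-methyl-2H-pyran-2-one F1. NaOAc in refluxing EtOH would close F1 by 6-endo oxa-Michael addition through its only free ortho-hydroxyl to the racemic 5-O-benzyl flavanone F2. Preparative supercritical-fluid chromatography on an amylose tris(3,5-dimethylphenylcarbamate) phase would separate the (2S)-enantiomer F3 from the (2R)-enantiomer F4, which could be re-racemised with NaOAc and recycled. Hydrogenolysis of F3 (H2, 10 % Pd/C, EtOAc–MeOH) would come back to the route at 17.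

Step 4 (reductive benzylation). The Knoevenagel condensation may stall on the hydrogen-bonded, electron-rich aldehyde, or a second pyrone may add to the arylidene intermediate faster than hydride is transferred. The fallback makes that double addition on purpose and reduces afterwards. It sets out from 7 and 5: with 5 (2.2 equiv) and piperidinium acetate in refluxing EtOH the bis(pyronyl)methane 3,3'-{[4-(benzyloxy)-2,6-dihydroxyphenyl]methanediyl}bis(6-ethyl-4-hydroxy-5-methyl-2H-pyran-2-one) F5 would form. Ionic hydrogenation (Et3SiH, CF3CO2H, CH2Cl2, 0 °C → rt) would ionise F5 by acid-induced retro-Michael loss of one pyrone to the quinone-methide cation and trap it with hydride, coming back to the route at 9; the released 5 could be re-used.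

Step 5 (Houben–Hoesch acetylation). The strong acid may cause cyclodehydration between the pyrone hydroxyl and a flanking phenol, loss of the benzyl ether, or incomplete ketimine formation. The fallback replaces direct C-acylation by O-acylation and acyl migration. It sets out from 9: Ac2O in pyridine would give the triacetate 3-(acetyloxy)-5-(benzyloxy)-2-{[4-(acetyloxy)-6-ethyl-5-methyl-2-oxo-2H-pyran-3-yl]methyl}phenyl acetate F6. A Fries rearrangement catalysed by Sc(OSO2CF3)3 (PhMe, 100 °C) would move one aryl acetyl group to a ring carbon; ortho and para migration lead to the same skeleton because C3 and C5 are equivalent. K2CO3 in MeOH at rt would remove the two remaining O-acetyl groups and come back to the route at 11.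

**Further compounds**
F1 | step 8 | 3-({4-(benzyloxy)-2,6-dihydroxy-3-[(2E)-3-phenylprop-2-enoyl]phenyl}methyl)-6-ethyl-4-hydroxy-5-methyl-2H-pyran-2-one | O=C(/C=C/c1ccccc1)c1c(OCc2ccccc2)cc(O)c(Cc2c(O)c(C)c(CC)oc2=O)c1O
F2 | step 8 | rac-5-(benzyloxy)-8-[(6-ethyl-4-hydroxy-5-methyl-2-oxo-2H-pyran-3-yl)methyl]-7-hydroxy-2-phenyl-2,3-dihydro-4H-chromen-4-one | O=C1CC(c2ccccc2)Oc2c(Cc3c(O)c(C)c(CC)oc3=O)c(O)cc(OCc3ccccc3)c12
F3 | step 8 | (2S)-5-(benzyloxy)-8-[(6-ethyl-4-hydroxy-5-methyl-2-oxo-2H-pyran-3-yl)methyl]-7-hydroxy-2-phenyl-2,3-dihydro-4H-chromen-4-one | O=C1C[C@@H](c2ccccc2)Oc2c(Cc3c(O)c(C)c(CC)oc3=O)c(O)cc(OCc3ccccc3)c12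
F4 | step 8 | (2R)-5-(benzyloxy)-8-[(6-ethyl-4-hydroxy-5-methyl-2-oxo-2H-pyran-3-yl)methyl]-7-hydroxy-2-phenyl-2,3-dihydro-4H-chromen-4-one | O=C1C[C@H](c2ccccc2)Oc2c(Cc3c(O)c(C)c(CC)oc3=O)c(O)cc(OCc3ccccc3)c12
F5 | step 4 | 3,3'-{[4-(benzyloxy)-2,6-dihydroxyphenyl]methanediyl}bis(6-ethyl-4-hydroxy-5-methyl-2H-pyran-2-one) | CCc1oc(=O)c(C(c2c(O)c(C)c(CC)oc2=O)c2c(O)cc(OCc3ccccc3)cc2O)c(O)c1C
F6 | step 5 | 3-(acetyloxy)-5-(benzyloxy)-2-{[4-(acetyloxy)-6-ethyl-5-methyl-2-oxo-2H-pyran-3-yl]methyl}phenyl acetate | CCc1oc(=O)c(Cc2c(OC(C)=O)cc(OCc3ccccc3)cc2OC(C)=O)c(OC(C)=O)c1C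
A1 | direct plan | 6-ethyl-4-hydroxy-5-methyl-2H-pyran-2-one | CCc1oc(=O)cc(O)c1C
A2 | direct plan | (2S)-pinocembrin, (2S)-5,7-dihydroxy-2-phenyl-2,3-dihydro-4H-chromen-4-one | Oc1cc(O)c2c(c1)O[C@H](c1ccccc1)CC2=O
A3 | direct plan | 6-ethyl-5-methyl-3-methylidene-2H-pyran-2,4(3H)-dione | CCC1=C(C)C(=O)C(=C)C(=O)O1
A4 | direct plan | (2S)-6-[(6-ethyl-4-hydroxy-5-methyl-2-oxo-2H-pyran-3-yl)methyl]-5,7-dihydroxy-2-phenyl-2,3-dihydro-4H-chromen-4-one | CCc1oc(=O)c(Cc2c(O)cc3c(c2O)C(=O)C[C@@H](c2ccccc2)O3)c(O)c1C
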